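The forms of the catalyst always sum to the loading, so the fraction of the charge turned per minute is the loading times the turnover frequency.

| setting | north-east | west | north | dawn | winter | autumn |
|---|---|---|---|---|---|---|
| starting material | 0.20 M | 0.20 M | 0.40 M | 0.20 M | 0.20 M | 0.20 M |
| second substrate | 1 equiv | 1 equiv | 1 equiv | 1.00 equiv | 1.00 equiv | 1.00 equiv |
| free catalyst | 1.4 mol% | 2.2 mol% | 1 mol% | 1 mol% | 1 mol% | 1 mol% |
| temperature | 2 °C | 19 °C | 2 °C | 10 °C | −5 °C | 25 °C |
| remark | run made earlier | run made earlier | run made earlier |  |  |  |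
| time |  |  |  | 1.5 h | 1.5 h | 1.5 h |

| run | time / min | target / % |
|---|---|---|
| north-east | 20.0 | 3.3 |
| north-east | 40.0 | 5.5 |
| north-east | 50.0 | 6.6 |
| north-east | 80.0 | 10.6 |
| north-east | 90.0 | 11.5 |
| north-east | 120 | 15.5 |
| west | 5.00 | 6.0 |
| west | 12.0 | 13.2 |
| west | 25.0 | 25.9 |
| west | 40.0 | 37.5 |
| west | 50.0 | 43.6 |
| west | 80.0 | 54.8 |
| north | 20.0 | 1.9 |
| north | 40.0 | 4.4 |
| north | 60.0 | 5.7 |
| north | 80.0 | 7.2 |
| north | 120 | 10.6 |

(each reading ± 0.3 percentage points)

1. the best flask by amount of target, in percent of the starting material charged; "all alike" if 1.5 percentage points covers them all (dawn / winter / autumn / all alike)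
2. amount of target at the end, in percent of the starting material charged, dawn
3. amount of target at the end, in percent of the starting material charged, winter
4. amount of target at the end, in percent of the starting material charged, autumn

- on the list of suspects stand: second substrate + free catalyst <-> catalyst intermediate B; starting material <-> dormant form; catalyst intermediate A -> free catalyst + target; target <-> isomer of the product; starting material + free catalyst <-> catalyst intermediate A; target -> over-reaction product; catalyst intermediate B -> free catalyst + second product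

I read the turnover frequency as target per catalyst per minute. At the last readings at 2 °C it is:

north-east: 0.0923 min⁻¹
north: 0.0883 min⁻¹

These agree although north holds twice the concentration, so I treat the rate as zero order in concentration. West's first reading gives 0.545 min⁻¹ at 19 °C. I carry the logarithm of the frequency straight through temperature:

dawn: 0.213 min⁻¹
winter: 0.0444 min⁻¹
autumn: 1.02 min⁻¹

Two times then judge each flask: the run time 90 min and the emptying time, the time the loading needs to turn the whole charge at that frequency, which is 470 min for dawn. Their ratio is the straight-line fraction converted: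

dawn: 0.192
winter: 0.0399
autumn: 0.919

Dawn and winter stay below 1, so I take these ratios as my estimates of their yields. Autumn's ratio is close to west's at its last reading, 0.960, where west reads 54.8%. I therefore expect autumn a little under that, and best.

The forecast says autumn, with dawn 19.5%, winter 4.2% and autumn 49.5%, “perhaps slightly less if over-reaction grows”.

Autumn gives 39.4%, dawn 18.4%, winter 3.43%.

    second substrate + free catalyst ⇌ catalyst intermediate B (K = 26.8 M⁻¹, k = 6.81 M⁻¹ min⁻¹, Ea = 60.0 kJ mol⁻¹, ΔH = −3.00 kJ mol⁻¹)
    starting material ⇌ dormant form (K = 0.332, k = 0.00359 min⁻¹, Ea = 92.0 kJ mol⁻¹, ΔH = 6.00 kJ mol⁻¹)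
    catalyst intermediate A → free catalyst + target (k = 1.54 min⁻¹, Ea = 81.0 kJ mol⁻¹)
    target ⇌ isomer of the product (K = 0.550, k = 0.0204 min⁻¹, Ea = 97.0 kJ mol⁻¹, ΔH = −50.0 kJ mol⁻¹)
    starting material + free catalyst ⇌ catalyst intermediate A (K = 7.80 M⁻¹, k = 333 M⁻¹ min⁻¹, Ea = 44.0 kJ mol⁻¹, ΔH = −79.0 kJ mol⁻¹)
    target → over-reaction product (k = 0.00119 min⁻¹, Ea = 91.0 kJ mol⁻¹)
    catalyst intermediate B → free catalyst + second product (k = 7.80 min⁻¹, Ea = 78.0 kJ mol⁻¹)
    (constants at 25 °C)

Autumn is best, at 39.4%, against the forecast's 49.5%. Beside that target, autumn holds 17.1% of the charge as isomer of the product at the asked time. Dawn's emptying time of 470 min, divided by the loading ratio 2.50, gives 188 min for the neighbour flask, dawn with 2.5 mol% of free catalyst, so its ratio is 0.479, and that flask reads 44.2%.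

All runs were computed for substances that don't exist.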